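The rate constants are those of an exercise.

Heating from 25 °C to 50 °C speeds the coupling of partner and intermediate by a factor of 4.2, but the making of target can be expected to speed up by less than that, since the balance that frees the intermediate shifts back as the flask warms.

all flasks: starting material 0.010 M; partner 0.0300 M; protic impurity 0.200 mM; time 3.0 min

| flask | remark | temperature |
|---|---|---|
| blue | at 50 °C until 40 s, from then on at 25 °C |  |
| amber |  | 50 °C |
| teal |  | 25 °C |
    partner + intermediate → target (k1 = 18000 L mol⁻¹ min⁻¹, Ea1 = 46.0 kJ mol⁻¹)
    starting material ⇌ intermediate + leaving ligand, settled at all times (K2 = 8.1 × 10⁻⁶ M, ΔH2 = −23.0 kJ mol⁻¹)
    starting material + protic impurity → quenched substrate (k3 = 310 L mol⁻¹ min⁻¹, Ea3 = 52.0 kJ mol⁻¹)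
    (constants at 25 °C)
- at 25 °C the constants are as listed, elsewhere as the activation energies and enthalpies make them
- which flask leads in amount of target, in percent of the starting material charged ("all alike" within 1.5 percentage points) (blue / amber / teal / all alike)
- how much target is there at the end, in percent of the starting material charged: blue
- how much target is there at the end, in percent of the starting material charged: amber
- how much target is there at the end, in percent of the starting material charged: teal

The balance holds the intermediate at its equilibrium constant times starting material, the resting state, over leaving ligand. Each target formed leaves one leaving ligand behind, so, with free intermediate left out of the count, target and leaving ligand rise together. The coupling therefore runs at the product of its rate constant and the equilibrium constant, times partner, times starting material, over leaving ligand. That product is 0.146 min⁻¹ at 25 °C; call it the throttled constant. Going to 50 °C multiplies the rate constant by 4.2 and the equilibrium constant by 0.488, so at 50 °C the throttled constant is 0.299 min⁻¹.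

Multiplied by time, and added up over the hot and cold stretches of blue, it makes a clock: teal 0.437, amber 0.897, blue 0.539. Amber has the longest clock.

In teal the protic impurity, which quenches starting material one for one, has a half-life near 0.224 min at the charged starting material, shorter than the run, and at 50 °C the quench is faster by a factor of 5.1. So take its whole charge off the starting material, leaving c = 9.80 mM. With a the partner charge and x the target, integration gives

c·ln(c/(c−x)) − a·ln(a/(a−x)) = (a−c)·clock.

Solve this for the x in the first logarithm, put the last x into the second, and start from x = c. Teal runs 8.61 mM, 8.39 mM, 8.34 mM. Blue runs 8.84 mM, 8.69 mM, 8.67 mM. Amber runs 9.34 mM, 9.31 mM, 9.30 mM. That commits to 83.4% for teal, 86.7% for blue and 93.0% for amber.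

The weak link is the quench in teal. Starting material stays above about 1.46 mM in this reckoning, so the reckoning puts the protic impurity left at the end in teal below 25.8% of its charge. Giving that share back raises c to 9.85 mM and teal to 8.36 mM, still less than blue, and amber stands ahead of blue by 6.4 percentage points, more than the margin.

The forecast named amber, with 86.6% for blue, 93% for amber and 83.5% for teal, reasoning that leaving ligand builds up “so it throttles its own release”. The simulation gives amber in the lead, with 86.6% for blue, 93.0% for amber and 83.4% for teal.

In amber the quench ran early, while protic impurity was there: 99.0% of its turnover up to the end lay behind it at 0.600 min. The coupling in amber ran across the 3.0 min, the midpoint of its turnover up to the end passed at 0.208 min, and amber's final 0.00930 M of leaving ligand, put into the law, returns a clock of 0.897. The neighbour like amber but with 0.017 M of starting material keeps amber's clock of 0.897, and the passes run 14.9 mM, 14.4 mM, 14.2 mM, or 83.5% of its charge; at 3.00 min that flask held 83.2% as target.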